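**Retrosynthetic overview**
1. Target ⇐ 8-O-angeloylation, 10-O-acetylation and dihydroxylation/oxidation of the C-1=C-10 alkene of a ten-membered E-cycloalkene carrying the cis-fused α-methylene lactone.
2. Lactone ⇐ γ-keto ester; ten-membered ring ⇐ anionic oxy-Cope ring expansion of a trans-1,2-dialkenylcyclohexanol (C-1–C-6 broken, C-8–C-9 formed), with the enolate alkylated in the same flask.
3. Cyclohexanol ⇐ 2-isopropenylcyclohexanone + (Z)-2-(benzyloxy)vinyllithium.
4. Ketone ⇐ enantioselective desymmetrisation (rhodium-catalysed isopropenyl 1,4-addition) of achiral 4,4-dimethoxycyclohexadienone, formed in the same flask by oxidative dearomatisation of 4-methoxyphenol.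
5. Ring order: six-membered ring A (from the arene) → ten-membered carbocycle → γ-lactone.

**Locants.** C-1 ring ketone, C-2 CH2, C-3 CH(OH), C-4 CH(CH3), C-5 CH2, C-6 CH–O (lactone), C-7 ring-fusion CH, C-8 CH–O (angelate), C-9 CH2, C-10 C(CH3)(OAc), C-11/C-12/C-13 lactone α-carbon/carbonyl/exocyclic CH2, C-14 methyl on C-10, C-15 methyl on C-4. The same locants are used for ring A (C-1 to C-6). With the ring drawn flat and numbered clockwise, β is towards the viewer. The target is 3β-OH, 4β-CH3, 6α-O, 7α-C-11, 8α-O, 10α-OAc, 10β-CH3 (3R,4S,6S,7S,8R,10S).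

**Assumption.** (S)-BINAP is taken to give the (S)-adduct 4, the sense found with simple cyclohexenones; if the sense is opposite, (R)-BINAP is used.

Step 1
Reactants: 1 4-methoxyphenol; 2 potassium trifluoro(prop-1-en-2-yl)borate
Product: 4 (S)-4,4-dimethoxy-5-(prop-1-en-2-yl)cyclohex-2-en-1-one, via quinone monoketal 3 (not isolated)
Conditions: PhI(OAc)2, MeOH, 0 °C; evaporate; then 2 (1.05 equiv), [Rh(cod)2]BF4 (3 mol %), (S)-BINAP, Et3N, toluene/H2O, 25 °C
Reagents that add atoms: methanol, CO; potassium trifluoro(prop-1-en-2-yl)borate (2), [K+].C=C(C)[B-](F)(F)F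
Why: Proposed new method: trivalent-iodine oxidation of the phenol in methanol gives the achiral monoketal (a standard oxidative dearomatisation), and in the same flask a monovalent-rhodium/(S)-BINAP complex takes the isopropenyl group from boron and inserts one of the two homotopic enone units on one face before protonolysis, which sets C-1 (closest known reaction: Hayashi–Miyaura 1,4-addition of potassium alkenyltrifluoroborates to cyclic enones and to a benzo-fused quinone monoketal).

Step 2
Reactants: 4 (S)-4,4-dimethoxy-5-(prop-1-en-2-yl)cyclohex-2-en-1-one; 5 iodomethane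
Product: 7 (2S,5S)-4,4-dimethoxy-2-methyl-5-(prop-1-en-2-yl)cyclohexan-1-one, via lithium enolate 6 (not isolated)
Conditions: LiBH(s-Bu)3, THF, −78 °C; then MeI, −78 to 0 °C
Reagents that add atoms: iodomethane (5), CI
Why: Reductive alkylation: conjugate hydride addition gives the regiodefined enolate, which is methylated on the face opposite the axial methoxy group of the ketal, so the C-4 methyl ends equatorial and trans to the isopropenyl group, which is also the thermodynamic arrangement at this epimerisable centre.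

Step 3
Reactants: 7 (2S,5S)-4,4-dimethoxy-2-methyl-5-(prop-1-en-2-yl)cyclohexan-1-one
Product: 8 (1R,2S,5S)-4,4-dimethoxy-2-methyl-5-(prop-1-en-2-yl)cyclohexan-1-ol
Conditions: LiBH(s-Bu)3, THF, −78 °C; H2O
Reagents that add atoms: none
Why: Bulky-hydride ketone reduction by equatorial attack gives the axial C-3 alcohol cis to the neighbouring equatorial methyl, the relationship found in the target.

Step 4
Reactants: 8 (1R,2S,5S)-4,4-dimethoxy-2-methyl-5-(prop-1-en-2-yl)cyclohexan-1-ol
Product: 10 (2S,4R,5S)-5-methyl-2-(prop-1-en-2-yl)-4-(triisopropylsilyloxy)cyclohexan-1-one, via silyl ether 9 (not isolated)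
Conditions: i-Pr3SiOTf, 2,6-lutidine, CH2Cl2, −78 to 0 °C; then (CO2H)2, THF/H2O, 25 °C
Reagents that add atoms: triisopropylsilyl trifluoromethanesulfonate, CC(C)[Si](C(C)C)(C(C)C)OS(=O)(=O)C(F)(F)F; water, O
Why: Silyl triflate protection of the hindered axial alcohol, then mild acid hydrolysis of the dimethyl ketal, unmasks the C-6 ketone without creating a stereocentre, and the α-isopropenyl centre stays in its more stable equatorial configuration.

Step 5
Reactants: 11 benzyl vinyl ether
Product: 13 (Z)-2-bromovinyl benzyl ether, via dibromide 12 (not isolated)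
Conditions: Br2, CH2Cl2, −78 °C; then i-Pr2NEt, −78 to 25 °C; Z isomer separated by distillation
Reagents that add atoms: bromine, BrBr
Why: Bromination of the enol ether and amine-induced dehydrobromination of the α-bromo ether (the method used for cis-2-ethoxyvinyl bromide) gives mainly the cis β-bromo enol ether, the isomer whose lithio derivative does not undergo anti β-elimination.

Step 6
Reactants: 10 (2S,4R,5S)-5-methyl-2-(prop-1-en-2-yl)-4-(triisopropylsilyloxy)cyclohexan-1-one; 13 (Z)-2-bromovinyl benzyl ether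
Product: 15 (1S,2S,4R,5S)-1-[(Z)-2-(benzyloxy)ethenyl]-5-methyl-2-(prop-1-en-2-yl)-4-(triisopropylsilyloxy)cyclohexan-1-ol, via vinyllithium 14 (not isolated)
Conditions: 13, t-BuLi (2 equiv), Et2O, −78 °C; then LaCl3·2LiCl, 10, THF, −78 °C; H2O
Reagents that add atoms: (Z)-2-bromovinyl benzyl ether (13), Br/C=C\OCc1ccccc1
Why: Bromine–lithium exchange with retention of geometry and lanthanum-promoted 1,2-addition to the enolisable ketone from the equatorial direction, anti to the neighbouring isopropenyl group, gives the trans-1,2-dialkenyl carbinol (both alkenyl groups equatorial, hydroxyl axial).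

Step 7
Reactants: 15 (1S,2S,4R,5S)-1-[(Z)-2-(benzyloxy)ethenyl]-5-methyl-2-(prop-1-en-2-yl)-4-(triisopropylsilyloxy)cyclohexan-1-ol; 16 methyl bromoacetate
Product: 19 methyl 2-[(1(10)E)-8α-benzyloxy-4β,10-dimethyl-6-oxo-3β-(triisopropylsilyloxy)cyclodec-1(10)-en-7α-yl]acetate, via potassium alkoxide 17 (not isolated), via potassium enolate 18 (not isolated)
Conditions: KH, 18-crown-6, THF, 0 to 25 °C; then BrCH2CO2Me, −78 °C
Reagents that add atoms: methyl bromoacetate (16), COC(=O)CBr
Why: Anionic oxy-Cope rearrangement through a chair, trans-decalin-like transition state breaks C-1–C-6 and forms C-8–C-9, giving the E C-1=C-10 alkene and relaying chirality from C-1/C-6 to C-8 (the cis benzyloxy group is pseudo-axial and ends α), and the enolate, whose β-benzyloxy group lies in the nodal plane so that β-elimination is retarded, is alkylated on its exposed face anti to the new C-8–C-9 bond, placing the acetate arm α and cis to O-8.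

Step 8
Reactants: 19 methyl 2-[(1(10)E)-8α-benzyloxy-4β,10-dimethyl-6-oxo-3β-(triisopropylsilyloxy)cyclodec-1(10)-en-7α-yl]acetate
Product: 21 cis-fused γ-lactone (6α-O–C-12; 8α-benzyloxy; 3β-triisopropylsilyloxy; 1(10)E-ene), via hydroxy ester 20 (not isolated)
Conditions: NaBH4, MeOH, −40 °C; then PPTS (cat.), CH2Cl2, 25 °C
Reagents that add atoms: none
Why: Chemoselective borohydride reduction of the ketone on its exposed face (anti to the transannular alkene) gives the 6α-alcohol syn to both neighbours, which closes the cis-fused γ-lactone by acid-catalysed lactonisation.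

Step 9
Reactants: 21 cis-fused γ-lactone; 22 dimethyl(methylidene)ammonium iodide; 5 iodomethane
Product: 26 α-methylene lactone (C-11=C-13), via lactone enolate 23 (not isolated), via Mannich base 24 (not isolated), via methiodide 25 (not isolated)
Conditions: LiN(i-Pr)2, THF, −78 °C; 22, −78 to 25 °C; then MeI, MeOH, 25 °C; then NaHCO3, CH2Cl2/H2O
Reagents that add atoms: dimethyl(methylidene)ammonium iodide (22), C=[N+](C)C.[I-]
Why: Mannich reaction of the lactone enolate with Eschenmoser's salt, quaternisation and Hofmann-type elimination install the exocyclic methylene without touching any stereocentre.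

Step 10
Reactants: 26 α-methylene lactone
Product: 27 1β,10α-diol
Conditions: OsO4 (2 mol %), N-methylmorpholine N-oxide, acetone/H2O, 0 °C
Reagents that add atoms: N-methylmorpholine N-oxide, C[N+]1([O-])CCOCC1; water, O
Why: Upjohn syn-dihydroxylation is selective for the electron-rich trisubstituted alkene over the acrylate, and attack on the exposed face of the alkene rotamer that keeps H-8 rather than the benzyloxy group inside the ring puts the tertiary C-10 oxygen α, syn to O-8.

Step 11
Reactants: 27 1β,10α-diol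
Product: 28 10α-hydroxy-1-ketone
Conditions: 2-iodoxybenzoic acid, DMSO, 25 °C
Reagents that add atoms: none
Why: Hypervalent-iodine oxidation converts the secondary alcohol of the vicinal diol into the ketone without glycol cleavage and leaves the tertiary C-10 centre unchanged.

Step 12
Reactants: 28 10α-hydroxy-1-ketone; 29 acetic anhydride
Product: 30 10α-acetoxy-1-ketone
Conditions: Ac2O, DMAP, Et3N, CH2Cl2, 25 to 40 °C
Reagents that add atoms: acetic anhydride (29), CC(=O)OC(C)=O
Why: DMAP-catalysed acylation of the only free hydroxyl, the tertiary α-ketol, installs the C-10 acetate with retention.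

Step 13
Reactants: 30 10α-acetoxy-1-ketone
Product: 31 8α-alcohol
Conditions: BCl3, C6HMe5, CH2Cl2, −78 °C; MeOH
Reagents that add atoms: none
Why: Lewis-acid debenzylation with pentamethylbenzene as benzyl-cation scavenger frees the C-8 hydroxyl at low temperature without affecting the silyl ether, the esters or the alkenes.

Step 14
Reactants: 31 8α-alcohol; 32 angelic acid
Product: 34 8α-angelate 3β-silyl ether, via mixed anhydride 33 (not isolated)
Conditions: 32, 2,4,6-Cl3C6H2COCl, Et3N, toluene, 25 °C; then 31, toluene, 60 °C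
Reagents that add atoms: angelic acid (32), C/C=C(/C)C(=O)O
Why: Yamaguchi esterification through the mixed anhydride acylates the only free (secondary) hydroxyl with retention at C-8 under conditions that preserve the Z geometry of the angeloyl group.

Step 15
Reactants: 34 8α-angelate 3β-silyl ether
Product: 35 target CNP0141210.3
Conditions: HF·pyridine, THF, 0 to 25 °C
Reagents that add atoms: none
Why: Fluoride-mediated desilylation under mildly acidic conditions frees the C-3 hydroxyl without base, so the β-hydroxy ketone, the tertiary acetate, the angelate and the α-methylene lactone survive.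

**Compound list**
1 | 4-methoxyphenol | COc1ccc(O)cc1 | starting material
2 | potassium trifluoro(prop-1-en-2-yl)borate | [K+].C=C(C)[B-](F)(F)F | starting material
3 | 4,4-dimethoxycyclohexa-2,5-dien-1-one | COC1(OC)C=CC(=O)C=C1 | intermediate
4 | (S)-4,4-dimethoxy-5-(prop-1-en-2-yl)cyclohex-2-en-1-one | CC(=C)[C@@H]1CC(=O)C=CC1(OC)OC | intermediate
5 | iodomethane | CI | starting material
6 | lithium (5S)-4,4-dimethoxy-5-(prop-1-en-2-yl)cyclohex-1-en-1-olate | CC(=C)[C@@H]1CC([O-])=CCC1(OC)OC.[Li+] | intermediate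
7 | (2S,5S)-4,4-dimethoxy-2-methyl-5-(prop-1-en-2-yl)cyclohexan-1-one | CC(=C)[C@@H]1CC(=O)[C@@H](C)CC1(OC)OC | intermediate
8 | (1R,2S,5S)-4,4-dimethoxy-2-methyl-5-(prop-1-en-2-yl)cyclohexan-1-ol | CC(=C)[C@@H]1C[C@@H](O)[C@@H](C)CC1(OC)OC | intermediate
9 | triisopropylsilyl ether of 8 | CC(=C)[C@@H]1C[C@@H](O[Si](C(C)C)(C(C)C)C(C)C)[C@@H](C)CC1(OC)OC | intermediate
10 | (2S,4R,5S)-5-methyl-2-(prop-1-en-2-yl)-4-(triisopropylsilyloxy)cyclohexan-1-one | CC(=C)[C@@H]1C[C@@H](O[Si](C(C)C)(C(C)C)C(C)C)[C@@H](C)CC1=O | intermediate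
11 | benzyl vinyl ether | C=COCc1ccccc1 | starting material
12 | [(1,2-dibromoethoxy)methyl]benzene | BrCC(Br)OCc1ccccc1 | intermediate
13 | (Z)-2-bromovinyl benzyl ether | Br/C=C\OCc1ccccc1 | intermediate
14 | (Z)-[2-(benzyloxy)ethenyl]lithium | [Li]/C=C\OCc1ccccc1 | intermediate
15 | (1S,2S,4R,5S)-1-[(Z)-2-(benzyloxy)ethenyl]-5-methyl-2-(prop-1-en-2-yl)-4-(triisopropylsilyloxy)cyclohexan-1-ol | CC(=C)[C@@H]1C[C@@H](O[Si](C(C)C)(C(C)C)C(C)C)[C@@H](C)C[C@@]1(O)/C=C\OCc1ccccc1 | intermediate
16 | methyl bromoacetate | COC(=O)CBr | starting material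
17 | potassium alkoxide of 15 | CC(=C)[C@@H]1C[C@@H](O[Si](C(C)C)(C(C)C)C(C)C)[C@@H](C)C[C@@]1([O-])/C=C\OCc1ccccc1.[K+] | intermediate
18 | potassium (1(10)E,6Z)-8α-benzyloxy-4β,10-dimethyl-3β-(triisopropylsilyloxy)cyclodeca-1(10),6-dien-6-olate | C/C1=C\C[C@@H](O[Si](C(C)C)(C(C)C)C(C)C)[C@@H](C)C/C([O-])=C/[C@H](OCc2ccccc2)C1.[K+] | intermediate
19 | methyl 2-[(1(10)E)-8α-benzyloxy-4β,10-dimethyl-6-oxo-3β-(triisopropylsilyloxy)cyclodec-1(10)-en-7α-yl]acetate | C/C1=C\C[C@@H](O[Si](C(C)C)(C(C)C)C(C)C)[C@@H](C)CC(=O)[C@H](CC(=O)OC)[C@H](OCc2ccccc2)C1 | intermediate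
20 | 6α-hydroxy ester from 19 (6α-OH, 7α-CH2CO2Me, 8α-OBn) | C/C1=C\C[C@@H](O[Si](C(C)C)(C(C)C)C(C)C)[C@@H](C)C[C@H](O)[C@H](CC(=O)OC)[C@H](OCc2ccccc2)C1 | intermediate
21 | cis-fused γ-lactone (6α-O, H-6 and H-7 β; 8α-OBn; 3β-OTIPS; 4β-CH3; 1(10)E-ene) | C/C1=C\C[C@@H](O[Si](C(C)C)(C(C)C)C(C)C)[C@@H](C)C[C@@H]2OC(=O)C[C@@H]2[C@H](OCc3ccccc3)C1 | intermediate
22 | dimethyl(methylidene)ammonium iodide | C=[N+](C)C.[I-] | starting material
23 | lithium enolate of lactone 21 | C/C1=C\C[C@@H](O[Si](C(C)C)(C(C)C)C(C)C)[C@@H](C)C[C@@H]2OC([O-])=C[C@@H]2[C@H](OCc3ccccc3)C1.[Li+] | intermediate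
24 | 11-(dimethylaminomethyl) lactone (C-11 epimers) | C/C1=C\C[C@@H](O[Si](C(C)C)(C(C)C)C(C)C)[C@@H](C)C[C@@H]2OC(=O)C(CN(C)C)[C@@H]2[C@H](OCc3ccccc3)C1 | intermediate
25 | trimethylammonium iodide of 24 | C/C1=C\C[C@@H](O[Si](C(C)C)(C(C)C)C(C)C)[C@@H](C)C[C@@H]2OC(=O)C(C[N+](C)(C)C)[C@@H]2[C@H](OCc3ccccc3)C1.[I-] | intermediate
26 | α-methylene lactone (11(13)-ene; 8α-OBn; 3β-OTIPS; 1(10)E-ene) | C/C1=C\C[C@@H](O[Si](C(C)C)(C(C)C)C(C)C)[C@@H](C)C[C@@H]2OC(=O)C(=C)[C@@H]2[C@H](OCc3ccccc3)C1 | intermediate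
27 | 1β,10α-diol (10β-CH3) of 26 | C[C@@]1(O)[C@@H](O)C[C@@H](O[Si](C(C)C)(C(C)C)C(C)C)[C@@H](C)C[C@@H]2OC(=O)C(=C)[C@@H]2[C@H](OCc3ccccc3)C1 | intermediate
28 | 10α-hydroxy-1-ketone | C[C@@]1(O)C(=O)C[C@@H](O[Si](C(C)C)(C(C)C)C(C)C)[C@@H](C)C[C@@H]2OC(=O)C(=C)[C@@H]2[C@H](OCc3ccccc3)C1 | intermediate
29 | acetic anhydride | CC(=O)OC(C)=O | starting material
30 | 10α-acetoxy-1-ketone (8α-OBn, 3β-OTIPS) | C[C@@]1(OC(C)=O)C(=O)C[C@@H](O[Si](C(C)C)(C(C)C)C(C)C)[C@@H](C)C[C@@H]2OC(=O)C(=C)[C@@H]2[C@H](OCc3ccccc3)C1 | intermediate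
31 | 8α-alcohol (10α-OAc, 3β-OTIPS) | C[C@@]1(OC(C)=O)C(=O)C[C@@H](O[Si](C(C)C)(C(C)C)C(C)C)[C@@H](C)C[C@@H]2OC(=O)C(=C)[C@@H]2[C@H](O)C1 | intermediate
32 | angelic acid, (Z)-2-methylbut-2-enoic acid | C/C=C(/C)C(=O)O | starting material
33 | (Z)-2-methylbut-2-enoic 2,4,6-trichlorobenzoic anhydride | C/C=C(/C)C(=O)OC(=O)c1c(Cl)cc(Cl)cc1Cl | intermediate
34 | 8α-angelate, 10α-acetate, 3β-triisopropylsilyl ether | C[C@@]1(OC(C)=O)C(=O)C[C@@H](O[Si](C(C)C)(C(C)C)C(C)C)[C@@H](C)C[C@@H]2OC(=O)C(=C)[C@@H]2[C@H](OC(=O)/C(C)=C\C)C1 | intermediate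
35 | CNP0141210.3 (3R,4S,6S,7S,8R,10S; 3β-OH, 4β-CH3, 6α,12-lactone, 8α-angelate, 10α-acetate, 1-ketone) | C[C@@]1(OC(C)=O)C(=O)C[C@@H](O)[C@@H](C)C[C@@H]2OC(=O)C(=C)[C@@H]2[C@H](OC(=O)/C(C)=C\C)C1 | target

**Step count.** 15 steps in total; the longest linear sequence is 14 steps (steps 1–4 and 6–15; step 5 makes reagent 13).

**Steps most likely to fail**

Step 1 (one-flask dearomatisation and desymmetrisation): iodobenzene or acetate may slow the rhodium catalyst, and the ee on this simple monoketal is untested. Fallback, setting out from 1: oxidise to 3 and isolate it, add CH2=C(CH3)MgBr with CuBr·SMe2 (cat.) and Me3SiCl to give the racemic adduct F1, and resolve F1 by preparative chromatography on a chiral stationary phase. The (S)-enantiomer is 4, where the route is rejoined. This replaces asymmetric catalysis by resolution.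

Step 7 (oxy-Cope and alkylation): the pseudo-axial benzyloxy group slows the rearrangement, and the β-benzyloxy enolate may lose benzyloxide or be protonated by the bromoacetate. Fallback, setting out from 15: generate enolate 18 as before but quench it at −78 °C with Me3SiCl to isolate the silyl enol ether F2. Alkylate F2 under Lewis-acid conditions (ZnBr2, CH2Cl2) with methyl chloro(phenylsulfanyl)acetate to give the phenylsulfanyl ester F3. Remove sulfur with Bu3SnH/AIBN to return to 19. This replaces the basic enolate alkylation by a neutral SN1-type alkylation.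

Step 10 (facial selectivity at C-10): the face taken by OsO4 depends on the alkene rotamer populated in the ten-membered ring, and this is the least secure stereochemical call in the route. Fallback, setting out from 26, for the case that the reagent prefers the other face: epoxidise with mCPBA, which takes that same face, to give the epoxide F4. Open F4 with acetic acid at the tertiary carbon with inversion to give the acetoxy alcohol F5, which has the C-10 acetate α. Oxidise the C-1 alcohol with 2-iodoxybenzoic acid to return at 30. Steps 11 and 12 are then not needed.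

Further compounds
F1 | step 1 | racemic 4,4-dimethoxy-5-(prop-1-en-2-yl)cyclohex-2-en-1-one | CC(=C)C1CC(=O)C=CC1(OC)OC
F2 | step 7 | (1(10)E,6Z)-8α-benzyloxy-4β,10-dimethyl-3β-(triisopropylsilyloxy)-6-(trimethylsilyloxy)cyclodeca-1(10),6-diene | C/C1=C\C[C@@H](O[Si](C(C)C)(C(C)C)C(C)C)[C@@H](C)C/C(O[Si](C)(C)C)=C/[C@H](OCc2ccccc2)C1
F3 | step 7 | methyl 2-(phenylsulfanyl) analogue of 19 (C-11 epimers) | C/C1=C\C[C@@H](O[Si](C(C)C)(C(C)C)C(C)C)[C@@H](C)CC(=O)[C@H](C(Sc2ccccc2)C(=O)OC)[C@H](OCc3ccccc3)C1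
F4 | step 10 | 1α,10β-epoxide of 26 (oxygen β on C-10, α on C-1) | C[C@]12O[C@@H]1C[C@@H](O[Si](C(C)C)(C(C)C)C(C)C)[C@@H](C)C[C@@H]3OC(=O)C(=C)[C@@H]3[C@H](OCc4ccccc4)C2
F5 | step 10 | 10α-acetoxy-1α-hydroxy compound (8α-OBn, 3β-OTIPS) | C[C@@]1(OC(C)=O)[C@H](O)C[C@@H](O[Si](C(C)C)(C(C)C)C(C)C)[C@@H](C)C[C@@H]2OC(=O)C(=C)[C@@H]2[C@H](OCc3ccccc3)C1
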